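Germacranolide numbering is used (C1 ketone, C2=C3 enol ether, C4=C5, C6 lactone carbinol, C8 ester carbinol, C10 quaternary). The nine-membered oxonine (O, C3–C10) is closed last, at C7–C8, on a precursor that already holds the furanone and a 3-(bromomethyl)butenolide. The key step, an intramolecular Nozaki–Hiyama–Kishi allylation, exploits the fact that lactone β-carbon C7 and carbinol C8 are the termini of an allylmetal–aldehyde pair. CrCl2 umpoles the C13 bromide, C7 attacks the C8 aldehyde, and one operation closes the ring, sets C7 and C8 and unveils the C11=C13 methylene. The precursor is a (Z)-alkene-linked furanone–bromobutenolide aldehyde.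

Key step: step 13

Remark: dioxolanone 1 (the cis pivalaldehyde acetal of (S)-lactic acid) is taken as a purchasable chiral-pool compound, and the target is taken to be the furanoheliangolide goyazensolide (6R,7R,8R,10R; 4Z).

Step 1
Reactants: 1 (2S,5S)-2-tert-butyl-5-methyl-1,3-dioxolan-4-one; 2 prenyl bromide (1-bromo-3-methylbut-2-ene)
Product: 4 (2S,5R)-2-tert-butyl-5-methyl-5-(3-methylbut-2-en-1-yl)-1,3-dioxolan-4-one, via lithium enolate 3 (not isolated)
Conditions: LiN(iPr)2, THF, −78 °C; then 2, −78 to −30 °C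
Reagents that add atoms: 2 prenyl bromide, CC(C)=CCBr
Why: Alkylation of the lactic acid acetal enolate (self-regeneration of stereocentres) should occur anti to the tert-butyl group, so prenyl replaces hydrogen with retention and sets the C10 quaternary centre as R.

Step 2
Reactants: 4 prenylated dioxolanone; 5 N,O-dimethylhydroxylamine hydrochloride
Product: 6 (2R)-2-hydroxy-N-methoxy-N,2,5-trimethylhex-4-enamide
Conditions: MeNH(OMe)·HCl, iPrMgCl, THF, −20 to 0 °C; aqueous NH4Cl
Reagents that add atoms: 5 N,O-dimethylhydroxylamine hydrochloride, CNOC.Cl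
Why: Aminolysis of the acylal lactone by the chloromagnesium amide (Weinreb amide formation) should open the ring and release pivalaldehyde from the hemiacetal alkoxide, without touching the quaternary centre.

Step 3
Reactants: 6 Weinreb amide; 7 ethynylmagnesium bromide
Product: 8 (4R)-4-hydroxy-4,7-dimethyloct-6-en-1-yn-3-one
Conditions: 7 (3 equiv), THF, 0 °C; cold aqueous NH4Cl
Reagents that add atoms: 7 ethynylmagnesium bromide, C#C[Mg]Br
Why: Acetylide addition to the Weinreb amide should stop at the chelated tetrahedral intermediate (one equivalent is spent on the hydroxyl), which gives the terminal α′-hydroxy ynone on cold work-up.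

Step 4
Reactants: 9 tert-butyldimethyl(prop-2-yn-1-yloxy)silane; 10 acrolein
Product: 12 (3S)-6-[(tert-butyldimethylsilyl)oxy]hex-1-en-4-yn-3-ol, via alkynyl(methyl)zinc 11 (not isolated)
Conditions: 9, Me2Zn, ProPhenol ligand (the enantiomer that gives the 3S alcohol), Ph3PO, toluene, 0 °C; then 10
Reagents that add atoms: 10 acrolein, C=CC=O
Why: Zinc–ProPhenol-catalysed enantioselective 1,2-alkynylation of an enal should set the C6 carbinol under catalyst control.

Step 5
Reactants: 12 enynol; 13 iodine
Product: 15 (3S,4Z)-6-[(tert-butyldimethylsilyl)oxy]-5-iodohexa-1,4-dien-3-ol, via cyclic vinylaluminate 14 (not isolated)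
Conditions: NaAlH2(OCH2CH2OMe)2, THF, 0 °C; then I2, −78 °C
Reagents that add atoms: 13 iodine, [I][I]
Why: Hydroxyl-directed trans-hydroalumination should deliver hydride to the proximal alkyne carbon and place aluminium on the distal one in a five-membered alkoxyaluminate, and iodinolysis with retention then gives the vinyl iodide with iodine cis to C6 (low temperature avoids β-elimination of the silyloxy group).

Step 6
Reactants: 15 iodo dienol; 16 acryloyl chloride
Product: 17 (3S,4Z)-6-[(tert-butyldimethylsilyl)oxy]-5-iodohexa-1,4-dien-3-yl prop-2-enoate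
Conditions: 16, iPr2NEt, CH2Cl2, −78 to 0 °C
Reagents that add atoms: 16 acryloyl chloride, C=CC(=O)Cl
Why: O-Acylation of the only hydroxyl masks the C6 oxygen, so that it cannot add to the ynone formed in step 8, and installs the acrylate used in steps 7 and 10.

Step 7
Reactants: 17 acrylate; 18 formaldehyde
Product: 19 (3S,4Z)-6-[(tert-butyldimethylsilyl)oxy]-5-iodohexa-1,4-dien-3-yl 2-(hydroxymethyl)prop-2-enoate
Conditions: aqueous HCHO, DABCO, 1,4-dioxane/H2O, 25 °C
Reagents that add atoms: 18 formaldehyde, C=O
Why: Morita–Baylis–Hillman reaction of the acrylate with formaldehyde should install the C13 hydroxymethyl group on C11 without touching the vinyl iodide or the silyl ether.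

Step 8
Reactants: 19 vinyl iodide; 8 hydroxy ynone
Product: 20 (3S,4E,9R)-5-{[(tert-butyldimethylsilyl)oxy]methyl}-9-hydroxy-9,12-dimethyl-8-oxotrideca-1,4,11-trien-6-yn-3-yl 2-(hydroxymethyl)prop-2-enoate
Conditions: Pd(PPh3)2Cl2 (5 mol %), CuI (10 mol %), iPr2NEt, THF, 0 to 25 °C
Reagents that add atoms: none
Why: Sonogashira coupling of the terminal ynone with the vinyl iodide should form the C3–C4 bond with retention of alkene geometry, a tertiary amine being used so that no N–H amine adds to the ynone.

Step 9
Reactants: 20 enynone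
Product: 21 (3S,4Z)-6-[(tert-butyldimethylsilyl)oxy]-5-[(5R)-5-methyl-5-(3-methylbut-2-en-1-yl)-4-oxo-4,5-dihydrofuran-2-yl]hexa-1,4-dien-3-yl 2-(hydroxymethyl)prop-2-enoate
Conditions: Ph3PAuNTf2 (5 mol %), CH2Cl2, 25 °C
Reagents that add atoms: none
Why: Gold-catalysed 5-endo-dig addition of the tertiary C10 hydroxyl to the ynone (cycloisomerisation of an α′-hydroxy ynone) should give the 3(2H)-furanone, the other oxygen functions being acylated, silylated or too remote to compete.

Step 10
Reactants: 21 furanone triene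
Product: 22 (5R)-5-[(1Z)-3-{[tert-butyl(dimethyl)silyl]oxy}-2-[(5R)-5-methyl-5-(3-methylbut-2-en-1-yl)-4-oxo-4,5-dihydrofuran-2-yl]prop-1-en-1-yl]-3-(hydroxymethyl)furan-2(5H)-one
Conditions: Hoveyda–Grubbs second-generation catalyst (10 mol %), toluene, 80 °C
Reagents that add atoms: none
Why: Ring-closing metathesis between the C7 vinyl group and the 1,1-disubstituted acrylate should close the five-membered butenolide (C6, C7, C11, C12, O), the trisubstituted prenyl, C4=C5 and enol ether alkenes being too hindered to engage and no base being present that could epimerise C6.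

Step 11
Reactants: 22 hydroxymethyl butenolide; 23 tetrabromomethane
Product: 24 (5R)-3-(bromomethyl)-5-[(1Z)-3-{[tert-butyl(dimethyl)silyl]oxy}-2-[(5R)-5-methyl-5-(3-methylbut-2-en-1-yl)-4-oxo-4,5-dihydrofuran-2-yl]prop-1-en-1-yl]furan-2(5H)-one
Conditions: CBr4, PPh3, CH2Cl2, 0 °C
Reagents that add atoms: 23 tetrabromomethane, BrC(Br)(Br)Br
Why: The Appel reaction should convert the primary allylic alcohol into the bromide under neutral conditions that leave the silyl ether and the base-sensitive γ-centre alone.

Step 12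
Reactants: 24 bromomethyl butenolide; 25 ozone
Product: 26 {(2R)-5-[(1Z)-1-[(2R)-4-(bromomethyl)-5-oxo-2,5-dihydrofuran-2-yl]-3-{[tert-butyl(dimethyl)silyl]oxy}prop-1-en-2-yl]-2-methyl-3-oxo-2,3-dihydrofuran-2-yl}acetaldehyde
Conditions: O3, pyridine, CH2Cl2, −78 °C; cold aqueous NaHSO4 wash
Reagents that add atoms: 25 ozone, [O-][O+]=O
Why: Ozonolysis should cleave the isolated, electron-rich prenyl alkene much faster than the three conjugated electron-poor alkenes, and pyridine converts the carbonyl oxide directly into the C8 aldehyde so that no phosphine or sulfide reductant meets the allylic bromide.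

Step 13
Reactants: 26 bromo aldehyde
Product: 28 (6R,7R,8S,10R)-15-O-(tert-butyldimethylsilyl)-8-O-demethacryloyl-8-epi-goyazensolide (tricyclic 8S alcohol), via trivalent allylchromium dichloride 27 (not isolated)
Conditions: CrCl2 (8 equiv), THF, 25 °C, slow addition of 26 to 2 mM final concentration; then water
Reagents that add atoms: none
Why: CrCl2 reduces the allylic bromide to the trivalent allylchromium species 27, whose γ-carbon C7 adds to the C8 aldehyde through a closed chair-like six-membered transition state with allylic transposition, so that the C7–C8 bond, the nine-membered oxonine and the exocyclic C11=C13 methylene arise in one operation. The closest known reaction type is the Nozaki–Hiyama–Kishi allylation of aldehydes with 3-(bromomethyl)furan-2(5H)-ones, together with the intramolecular chromium-mediated closures of nine-membered oxacycles in oxygen-bridged cyclodecanes. The oxonine closes in a 9-exo-trig mode at the aldehyde carbon. C7 is controlled by C6: the aldehyde is expected to reach the butenolide face anti to the C6–C5 bond, which gives the trans-fused lactone and a staggered C5–C6–C7–C8 torsion that the nine-membered ring accommodates, whereas the syn approach would eclipse these bonds. C8 is controlled by the chair: the ring tether (C9) can only lie anti to C11 and the chromium-bound oxygen must sit on the C13 side, which leads to the 8S alcohol, the C8 epimer of the natural series, corrected by inversion in step 14. The step needs aldehyde-over-ketone chemoselectivity, secured by the low reactivity of trivalent allylchromium toward the vinylogous ester carbonyl C1 and the lactone, and cyclisation over oligomerisation, secured by slow addition at high dilution and by the cis C4=C5 bond and the planar furanone that hold C7 and C8 close.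

Step 14
Reactants: 28 tricyclic 8S alcohol; 29 methacrylic acid
Product: 30 15-O-(tert-butyldimethylsilyl)goyazensolide (6R,7R,8R,10R)
Conditions: 29, PPh3, DIAD, toluene, 0 to 25 °C
Reagents that add atoms: 29 methacrylic acid, C=C(C)C(=O)O
Why: Mitsunobu esterification should displace the activated C8 oxygen by methacrylate with inversion (SN2), turning 8S into the required 8R ester.

Step 15
Reactants: 30 silyl ether
Product: 31 goyazensolide (target)
Conditions: HF·pyridine, THF, 0 °C
Reagents that add atoms: none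
Why: Fluoride cleavage of the primary silyl ether under buffered acidic conditions should leave both esters, the furanone and the exo-methylene lactone untouched.

Compound list
1 | (2S,5S)-2-tert-butyl-5-methyl-1,3-dioxolan-4-one | C[C@@H]1O[C@@H](OC1=O)C(C)(C)C | starting material
2 | prenyl bromide (1-bromo-3-methylbut-2-ene) | CC(C)=CCBr | starting material
3 | lithium (2S)-2-tert-butyl-5-methyl-1,3-dioxol-4-olate | [Li+].CC1=C([O-])O[C@H](O1)C(C)(C)C | intermediate
4 | (2S,5R)-2-tert-butyl-5-methyl-5-(3-methylbut-2-en-1-yl)-1,3-dioxolan-4-one | CC(C)=CC[C@@]1(C)O[C@@H](OC1=O)C(C)(C)C | intermediate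
5 | N,O-dimethylhydroxylamine hydrochloride | CNOC.Cl | starting material
6 | (2R)-2-hydroxy-N-methoxy-N,2,5-trimethylhex-4-enamide | CC(C)=CC[C@@](C)(O)C(=O)N(C)OC | intermediate
7 | ethynylmagnesium bromide | C#C[Mg]Br | starting material
8 | (4R)-4-hydroxy-4,7-dimethyloct-6-en-1-yn-3-one | C#CC(=O)[C@](C)(O)CC=C(C)C | intermediate
9 | tert-butyldimethyl(prop-2-yn-1-yloxy)silane | C#CCO[Si](C)(C)C(C)(C)C | starting material
10 | acrolein | C=CC=O | starting material
11 | {3-[(tert-butyldimethylsilyl)oxy]prop-1-yn-1-yl}(methyl)zinc | C[Zn]C#CCO[Si](C)(C)C(C)(C)C | intermediate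
12 | (3S)-6-[(tert-butyldimethylsilyl)oxy]hex-1-en-4-yn-3-ol | C=C[C@H](O)C#CCO[Si](C)(C)C(C)(C)C | intermediate
13 | iodine | [I][I] | starting material
14 | sodium cyclic alkoxy(vinyl)aluminate (five-membered oxa-aluminacycle from 12) | [Na+].C=C[C@@H]1O[Al-](OCCOC)(OCCOC)C(CO[Si](C)(C)C(C)(C)C)=C1 | intermediate
15 | (3S,4Z)-6-[(tert-butyldimethylsilyl)oxy]-5-iodohexa-1,4-dien-3-ol | C=C[C@H](O)/C=C(\I)CO[Si](C)(C)C(C)(C)C | intermediate
16 | acryloyl chloride | C=CC(=O)Cl | starting material
17 | (3S,4Z)-6-[(tert-butyldimethylsilyl)oxy]-5-iodohexa-1,4-dien-3-yl prop-2-enoate | C=CC(=O)O[C@@H](C=C)/C=C(\I)CO[Si](C)(C)C(C)(C)C | intermediate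
18 | formaldehyde | C=O | starting material
19 | (3S,4Z)-6-[(tert-butyldimethylsilyl)oxy]-5-iodohexa-1,4-dien-3-yl 2-(hydroxymethyl)prop-2-enoate | C=C(CO)C(=O)O[C@@H](C=C)/C=C(\I)CO[Si](C)(C)C(C)(C)C | intermediate
20 | (3S,4E,9R)-5-{[(tert-butyldimethylsilyl)oxy]methyl}-9-hydroxy-9,12-dimethyl-8-oxotrideca-1,4,11-trien-6-yn-3-yl 2-(hydroxymethyl)prop-2-enoate | C=C(CO)C(=O)O[C@@H](C=C)/C=C(\C#CC(=O)[C@](C)(O)CC=C(C)C)CO[Si](C)(C)C(C)(C)C | intermediate
21 | (3S,4Z)-6-[(tert-butyldimethylsilyl)oxy]-5-[(5R)-5-methyl-5-(3-methylbut-2-en-1-yl)-4-oxo-4,5-dihydrofuran-2-yl]hexa-1,4-dien-3-yl 2-(hydroxymethyl)prop-2-enoate | C=C(CO)C(=O)O[C@@H](C=C)/C=C(\C1=CC(=O)[C@@](C)(CC=C(C)C)O1)CO[Si](C)(C)C(C)(C)C | intermediate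
22 | (5R)-5-[(1Z)-3-{[tert-butyl(dimethyl)silyl]oxy}-2-[(5R)-5-methyl-5-(3-methylbut-2-en-1-yl)-4-oxo-4,5-dihydrofuran-2-yl]prop-1-en-1-yl]-3-(hydroxymethyl)furan-2(5H)-one | OCC1=C[C@H](OC1=O)/C=C(\C2=CC(=O)[C@@](C)(CC=C(C)C)O2)CO[Si](C)(C)C(C)(C)C | intermediate
23 | tetrabromomethane | BrC(Br)(Br)Br | starting material
24 | (5R)-3-(bromomethyl)-5-[(1Z)-3-{[tert-butyl(dimethyl)silyl]oxy}-2-[(5R)-5-methyl-5-(3-methylbut-2-en-1-yl)-4-oxo-4,5-dihydrofuran-2-yl]prop-1-en-1-yl]furan-2(5H)-one | BrCC1=C[C@H](OC1=O)/C=C(\C2=CC(=O)[C@@](C)(CC=C(C)C)O2)CO[Si](C)(C)C(C)(C)C | intermediate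
25 | ozone | [O-][O+]=O | starting material
26 | {(2R)-5-[(1Z)-1-[(2R)-4-(bromomethyl)-5-oxo-2,5-dihydrofuran-2-yl]-3-{[tert-butyl(dimethyl)silyl]oxy}prop-1-en-2-yl]-2-methyl-3-oxo-2,3-dihydrofuran-2-yl}acetaldehyde | BrCC1=C[C@H](OC1=O)/C=C(\C2=CC(=O)[C@@](C)(CC=O)O2)CO[Si](C)(C)C(C)(C)C | intermediate
27 | trivalent allylchromium dichloride derived from 26 (chromium on C13) | Cl[Cr](Cl)CC1=C[C@H](OC1=O)/C=C(\C2=CC(=O)[C@@](C)(CC=O)O2)CO[Si](C)(C)C(C)(C)C | intermediate
28 | (6R,7R,8S,10R)-15-O-(tert-butyldimethylsilyl)-8-O-demethacryloyl-8-epi-goyazensolide | O[C@H]1C[C@@]2(C)OC(=CC2=O)/C(CO[Si](C)(C)C(C)(C)C)=C\[C@H]2OC(=O)C(=C)[C@@H]21 | intermediate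
29 | methacrylic acid | C=C(C)C(=O)O | starting material
30 | 15-O-(tert-butyldimethylsilyl)goyazensolide (6R,7R,8R,10R) | C=C(C)C(=O)O[C@@H]1C[C@@]2(C)OC(=CC2=O)/C(CO[Si](C)(C)C(C)(C)C)=C\[C@H]2OC(=O)C(=C)[C@@H]21 | intermediate
31 | goyazensolide (6R,7R,8R,10R; 4Z), CNP0180483.5 | C=C(C)C(=O)O[C@@H]1C[C@@]2(C)OC(=CC2=O)/C(CO)=C\[C@H]2OC(=O)C(=C)[C@@H]21 | target

Total step count: 15. Longest linear sequence: 12 steps (steps 4 to 15, from 9 and 10); the branch of steps 1 to 3 joins at step 8.

Steps most likely to fail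

1. Step 13 (key step). Strain in the oxygen-bridged transition state may slow C7–C8 bond formation so that protonation or dimerisation of the allylchromium species takes over, and approach to the wrong butenolide face would give the cis-fused lactone. The fallback changes the order of ring formation: the carbocycle is closed before the oxygen bridge is made. It sets out from 19. Ring-closing metathesis (Hoveyda–Grubbs second-generation catalyst, toluene, 80 °C) would give the iodo butenolide F1, and Sonogashira coupling with 8 (Pd(PPh3)2Cl2, CuI, iPr2NEt, THF, 0 °C) the unbridged butenolide ynone F2. Appel bromination (CBr4, PPh3) would give the allylic bromide F3, and ozonolysis of the prenyl group (O3, pyridine, −78 °C) the unbridged bromo aldehyde F4. CrCl2 in THF at high dilution would then close the less strained ten-membered carbocyclic ynone F5 by the same C7–C8 allylation. Transannular gold-catalysed 5-endo-dig addition of the C10 hydroxyl to the ynone (Ph3PAuNTf2, CH2Cl2) would create the furanone and the oxonine together and come back to the route at 28.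

2. Step 8. The free hydroxy ynone may cycloisomerise or oligomerise under the copper and amine before it is intercepted by the vinylpalladium species, and zerovalent palladium may ionise the bis-allylic ester. The fallback masks the hydroxyl and moves its release into the cyclisation step. It sets out from 6. Silylation (Me3SiCl, imidazole, DMF) would give the silylated Weinreb amide F6, and ethynylmagnesium bromide the silylated ynone F7. Sonogashira coupling of F7 with 19 would give the silyl-protected enynone F8, and Ph3PAuNTf2 in CH2Cl2/MeOH would remove the trimethylsilyl group and cyclise in the same pot, coming back to the route at 21.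

3. Step 14. SN2 substitution at the hindered C8 has to occur from the lactone side and may be slow, so that elimination toward C7 or C9 and phosphine addition to the exo-methylene compete. The fallback corrects C8 by oxidation and reduction instead of substitution. It sets out from 28. Dess–Martin periodinane (NaHCO3, CH2Cl2) would give the C8 ketone F9. Luche reduction (NaBH4, CeCl3·7H2O, MeOH, −78 °C), with hydride expected from the open outer face on which the chromium-bound oxygen sat, would give the 8R alcohol F10. Acylation with methacrylic anhydride (Et3N, DMAP, CH2Cl2) would come back to the route at 30.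

Further compounds
F1 | step 13 | (5S)-5-[(1Z)-3-{[tert-butyl(dimethyl)silyl]oxy}-2-iodoprop-1-en-1-yl]-3-(hydroxymethyl)furan-2(5H)-one | OCC1=C[C@H](OC1=O)/C=C(\I)CO[Si](C)(C)C(C)(C)C
F2 | step 13 | (5R)-5-[(1E,6R)-2-({[tert-butyl(dimethyl)silyl]oxy}methyl)-6-hydroxy-6,9-dimethyl-5-oxodeca-1,8-dien-3-yn-1-yl]-3-(hydroxymethyl)furan-2(5H)-one | OCC1=C[C@H](OC1=O)/C=C(\C#CC(=O)[C@](C)(O)CC=C(C)C)CO[Si](C)(C)C(C)(C)C
F3 | step 13 | 3-(bromomethyl) analogue of F2 (allylic bromide) | BrCC1=C[C@H](OC1=O)/C=C(\C#CC(=O)[C@](C)(O)CC=C(C)C)CO[Si](C)(C)C(C)(C)C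
F4 | step 13 | unbridged bromo aldehyde (prenyl group of F3 cleaved to the C8 aldehyde) | BrCC1=C[C@H](OC1=O)/C=C(\C#CC(=O)[C@](C)(O)CC=O)CO[Si](C)(C)C(C)(C)C
F5 | step 13 | ten-membered carbocyclic ynone diol with α-methylene lactone (C6, C7, C8, C10 as in 28; no oxygen bridge) | O[C@H]1C[C@@](C)(O)C(=O)C#C/C(CO[Si](C)(C)C(C)(C)C)=C\[C@H]2OC(=O)C(=C)[C@@H]21
F6 | step 8 | (2R)-N-methoxy-N,2,5-trimethyl-2-[(trimethylsilyl)oxy]hex-4-enamide | CC(C)=CC[C@@](C)(O[Si](C)(C)C)C(=O)N(C)OC
F7 | step 8 | (4R)-4,7-dimethyl-4-[(trimethylsilyl)oxy]oct-6-en-1-yn-3-one | C#CC(=O)[C@](C)(O[Si](C)(C)C)CC=C(C)C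
F8 | step 8 | 9-O-trimethylsilyl ether of 20 | C=C(CO)C(=O)O[C@@H](C=C)/C=C(\C#CC(=O)[C@](C)(O[Si](C)(C)C)CC=C(C)C)CO[Si](C)(C)C(C)(C)C
F9 | step 14 | C8 ketone derived from 28 | O=C1C[C@@]2(C)OC(=CC2=O)/C(CO[Si](C)(C)C(C)(C)C)=C\[C@H]2OC(=O)C(=C)[C@@H]21
F10 | step 14 | (6R,7R,8R,10R)-15-O-(tert-butyldimethylsilyl)-8-O-demethacryloylgoyazensolide (8R alcohol) | O[C@@H]1C[C@@]2(C)OC(=CC2=O)/C(CO[Si](C)(C)C(C)(C)C)=C\[C@H]2OC(=O)C(=C)[C@@H]21
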